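All constants come from no measurement; the run is a simulation.

In a one-step world, where free monomer could only enter chains, a chain's length would be the charge divided by the chains begun. This flask also gives monomer back, so you reckon it in two rounds.

all flasks: free monomer 0.0050 M (fed, over 50 s); impurity 68 µM; time 8.0 min

| run | pre-initiator |
|---|---|
| cedar | 0.45 mM |
| maple | 1.5 mM |

* which of the two ends with the longer chains by the average number of monomer units in a chain (chains begun, living or dead) ("neither" if they lie within 10%) (cedar / maple / neither)
* average number of monomer units in a chain (chains begun, living or dead) at the end, cedar
* average number of monomer units in a chain (chains begun, living or dead) at the end, maple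

- the average divides the monomer in chains by the number of chains begun, living and dead together
- run time (cedar): 8.0 min

    free monomer + living end → monomer in chains + living end, rate k1*[living end]*[free monomer] (k1 = 155 L mol⁻¹ s⁻¹)
    monomer in chains + living end → free monomer + living end, rate k2*[living end] as long as [monomer in chains] is above zero (k2 = 0.0743 s⁻¹)
    pre-initiator → initiator (k3 = 0.631 s⁻¹)
    free monomer + initiator → living end + monomer in chains (k4 = 93.2 L mol⁻¹ s⁻¹)
    initiator + impurity → spent initiator (k5 = 1.25 × 10⁵ L mol⁻¹ s⁻¹)

1. What is in the flask now. Pre-initiator becomes initiator with a half-life of 1.1 s, shorter than the 50 s feed. Impurity takes initiator at 8.50 s⁻¹, while free monomer takes it at 0.466 s⁻¹ even if its whole charge stood there at once, so you reckon on losing 68 µM of initiator to impurity.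

2. First round. Chains begun, as a fraction of the monomer charge, are 0.0764 in cedar and 0.286 in maple. With every unit bound, cedar's chains hold 13.1 units.

3. Second round. As long as there is monomer in chains, each living end returns monomer at 0.0743 s⁻¹, whatever the free monomer stands at, and it takes monomer up at 155 L mol⁻¹ s⁻¹ times the free monomer, so in both flasks uptake and return balance with 0.0959 of the charge free. The remainder, 0.904, is the bound share: the fraction of the charge held in chains at that balance.

4. Check by putting the answer back. With free monomer at that balance, initiator's half-life is 15.5 s, shorter than 8.0 min, so the chains begun still stand.

5. What you will find. Length is bound share over chains begun: 11.8 in cedar, 3.16 in maple.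

The forecast names cedar, with 11.83 and 3.16, holding that “The rest initiates completely”.

The flask gives 11.8 for cedar and 3.16 for maple, so cedar has the longer chains. At 8.00 min, maple holds 0.00143 M of living end. Set against the charge, that reading gives a length of 3.16 from the bound share.

Now take cedar with 1.2 × 10⁻⁴ M of impurity. The same bound share gives 13.7, and the flask gives 13.7.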